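Retrosynthetic overview (ring positions as in hexahydro-1H-cyclopenta[c]isoxazole: N1, O2, C3, C3a, C4, C5, C6, C6a)
- Pyrinodemin B ⇒ (C3–H, hydride to the convex face of a bicyclic oxocarbenium ion) cis-fused cyclic hemiketal ⇒ (O2–C3, ring–chain tautomerism) 2-(N-hydroxyamino)cyclopentyl ketone. The isoxazolidine is closed last, with C3 at the ketone oxidation level.
- Aminocyclopentyl ketone ⇒ strain-release formal [3+2] of an N-cyclopropyl O-silyl hydroxylamine (C6a–C6–C5) with a vinyl ketone (C3a=C4). Opening the cyclopropane forms C4–C5 and C3a–C6a in one operation and joins both pyridylalkyl arms.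
- Enabling feature: in the cyclopentane ring the nitrogen sits on C6a, directly beside C3a, which carries the oxygenated carbon C3. An aminocyclopentane is an aminocyclopropane plus an alkene, and C3 as a carbonyl both polarises that alkene and later accepts the N–O oxygen of the isoxazolidine ring.
- Arms: lateral alkylation of 3-picoline, then N-alkylation of N-cyclopropylhydroxylamine (amine arm); B-alkyl Suzuki coupling of a non-8-enoic Weinreb amide with 3-bromopyridine, then vinyl Grignard (enone arm).
- Ring order: cyclopentane first (step 7), isoxazolidine second (steps 8 and 9). C6a is set in step 7 (chiral counter-anion), C3a by epimerisation into the cis-fused hemiketal, C3 by convex-face hydride.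

Key step: step 7

Remark: every starting material is taken to be a catalogue item, and of the two enantiomers of the chiral counter-anion in step 7 the one that leads to the (R) aminated carbon is used.

Step 1
Reactants: 1 3-methylpyridine; 2 1,12-dibromododecane
Product: 4 3-(13-bromotridecyl)pyridine, via (pyridin-3-ylmethyl)lithium 3 (not isolated)
Conditions: LiN(iPr)2 (LDA), THF, −78 °C; then 2 (3 equiv), −78 °C to rt
Reagents that add atoms: none
Why: Lateral lithiation of 3-picoline and SN2 alkylation of the picolyl anion, with excess dibromide to limit double alkylation.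

Step 2
Reactants: 4 3-(13-bromotridecyl)pyridine; 5 N-cyclopropylhydroxylamine hydrochloride
Product: 6 N-cyclopropyl-N-[13-(pyridin-3-yl)tridecyl]hydroxylamine
Conditions: 5 (3 equiv), K2CO3, KI (cat.), MeCN, 50 °C, argon
Reagents that add atoms: none
Why: SN2 N-alkylation of an N-monosubstituted hydroxylamine, whose alpha-effect nitrogen is more nucleophilic than its oxygen or the pyridine nitrogen, with excess 5 to suppress self-quaternisation of 4.

Step 3
Reactants: 6 N-cyclopropyl-N-[13-(pyridin-3-yl)tridecyl]hydroxylamine
Product: 7 N-cyclopropyl-N-[13-(pyridin-3-yl)tridecyl]-O-(triisopropylsilyl)hydroxylamine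
Conditions: iPr3SiCl, imidazole, DMF, rt
Reagents that add atoms: triisopropylsilyl chloride, CC(C)[Si](Cl)(C(C)C)C(C)C
Why: O-silylation of the only hydroxyl group (silyl ether formation), which blocks nitroxide formation in step 7 and is removed by fluoride in step 8.

Step 4
Reactants: 8 non-8-enoic acid
Product: 10 N-methoxy-N-methylnon-8-enamide, via 1-(non-8-enoyl)imidazole 9 (not isolated)
Conditions: 1,1'-carbonyldiimidazole, CH2Cl2, rt; then MeNH(OMe)·HCl, rt
Reagents that add atoms: N,O-dimethylhydroxylamine hydrochloride, CNOC.Cl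
Why: Weinreb amide formation by aminolysis of the acyl imidazolide.

Step 5
Reactants: 10 N-methoxy-N-methylnon-8-enamide; 11 3-bromopyridine
Product: 13 N-methoxy-N-methyl-9-(pyridin-3-yl)nonanamide, via B-alkyl-9-BBN adduct 12 (not isolated)
Conditions: 9-BBN, THF, 0 °C to rt; then 11, PdCl2(dppf) (3 mol%), K3PO4 (aq.), DMF, 60 °C
Reagents that add atoms: none
Why: Anti-Markovnikov hydroboration of the terminal alkene followed by B-alkyl Suzuki–Miyaura coupling, both of which tolerate the Weinreb amide.

Step 6
Reactants: 13 N-methoxy-N-methyl-9-(pyridin-3-yl)nonanamide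
Product: 14 11-(pyridin-3-yl)undec-1-en-3-one
Conditions: CH2=CHMgBr, THF, −78 to 0 °C; inverse quench into cold 1 M HCl, extraction at pH 6; used at once
Reagents that add atoms: vinylmagnesium bromide, C=C[Mg]Br
Why: Weinreb ketone synthesis, in which the chelated tetrahedral intermediate prevents over-addition and the acidic quench keeps the liberated amine from adding to the vinyl ketone.

Step 7
Reactants: 7 N-cyclopropyl-N-[13-(pyridin-3-yl)tridecyl]-O-(triisopropylsilyl)hydroxylamine; 14 11-(pyridin-3-yl)undec-1-en-3-one
Product: 16 1-[(2R)-2-{[13-(pyridin-3-yl)tridecyl][(triisopropylsilyl)oxy]amino}cyclopentyl]-9-(pyridin-3-yl)nonan-1-one (2R fixed; both epimers at ring C1), via ring-opened distonic radical cation 15 (not isolated)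
Conditions: 14 (3 equiv), 9-mesityl-3,6-di-tert-butyl-10-phenylacridinium salt of a confined chiral imidodiphosphorimidate (IDPi) anion (5 mol%), CH2Cl2/toluene, 450 nm LEDs, −40 °C, degassed
Reagents that add atoms: none
Why: Proposed new method: the excited acridinium removes one electron from the silyloxyamine nitrogen of 7, the aminium radical cation opens its cyclopropane (release of about 27 kcal/mol of ring strain) to the distonic radical cation 15 with a primary radical at C5 and an N-silyloxy iminium at C6a, the nucleophilic radical adds to the CH2 terminus of enone 14 (Giese addition, bond C4–C5), the resulting alpha-keto radical closes on the iminium carbon (bond C3a–C6a), and the acridinyl radical returns the electron to give neutral 16. The closest known reaction type is the visible-light photoredox formal [3+2] cycloaddition of N-aryl cyclopropylamines with electron-poor alkenes, including its ion-pair-controlled asymmetric variants with N-cyclopropyl ureas; new here are the N-alkyl-N-silyloxy nitrogen, which is harder to oxidise (hence the strongly oxidising acridinium), and stereocontrol by ion pairing alone. Only the cyclopentane closes in this step, in a 5-exo-trig attack of the C3a radical on the C6a=N bond. C6a is set in that closure by the chiral counter-anion, which stays paired with the iminium cation and shields one of its faces; C3a forms without control, but it is alpha to the ketone and is corrected in step 8. The step needs regioselective radical attack at the unsubstituted enone carbon (secured by the polarised vinyl ketone), chemoselective oxidation (the silyloxyamine is much easier to oxidise than the two pyridine rings) and an iminium that stays cationic (no N–H to lose and a bulky silyl group that resists transfer), so that no achiral neutral acceptor competes.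

Step 8
Reactants: 16 1-[(2R)-2-{[13-(pyridin-3-yl)tridecyl][(triisopropylsilyl)oxy]amino}cyclopentyl]-9-(pyridin-3-yl)nonan-1-one
Product: 18 (3aS,6aR)-3-[8-(pyridin-3-yl)octyl]-1-[13-(pyridin-3-yl)tridecyl]hexahydro-1H-cyclopenta[c][1,2]oxazol-3-ol (cis-fused hemiketal; both C3 anomers), via open-chain N-hydroxy amino ketone 17 (not isolated)
Conditions: Bu4NF (1.2 equiv), THF, 0 °C to rt; then DBU (0.2 equiv), rt, until the trans isomer is consumed
Reagents that add atoms: none
Why: Fluoride desilylation frees the hydroxylamine, whose oxygen adds to the ketone (ring–chain tautomerism of a beta-hydroxyamino ketone), while base epimerises C3a through the enolate so that both epimers converge on the cis-fused hemiketal, the only ring fusion without prohibitive strain, which fixes C3a as (S) relative to (R)-C6a.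

Step 9
Reactants: 18 (3aS,6aR)-3-[8-(pyridin-3-yl)octyl]-1-[13-(pyridin-3-yl)tridecyl]hexahydro-1H-cyclopenta[c][1,2]oxazol-3-ol
Product: 19 pyrinodemin B, (3S,3aS,6aR)-3-[8-(pyridin-3-yl)octyl]-1-[13-(pyridin-3-yl)tridecyl]hexahydro-1H-cyclopenta[c][1,2]oxazole
Conditions: Et3SiH (5 equiv), Me3SiOTf (4 equiv), CH2Cl2, −78 to −30 °C; NaHCO3 (aq.)
Reagents that add atoms: none
Why: Ionic hydrogenation of the hemiketal, in which Me3SiOTf ionises C3 to the bicyclic oxocarbenium ion and triethylsilane delivers hydride to the convex face of the cis-fused bicycle, placing H3 cis to H3a and H6a and the octyl chain on the concave face, i.e. (3S).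

Compound list
1 | 3-methylpyridine (3-picoline) | Cc1cccnc1 | starting material
2 | 1,12-dibromododecane | BrCCCCCCCCCCCCBr | starting material
3 | (pyridin-3-ylmethyl)lithium | [Li]Cc1cccnc1 | intermediate
4 | 3-(13-bromotridecyl)pyridine | BrCCCCCCCCCCCCCc1cccnc1 | intermediate
5 | N-cyclopropylhydroxylamine hydrochloride | ONC1CC1.Cl | starting material
6 | N-cyclopropyl-N-[13-(pyridin-3-yl)tridecyl]hydroxylamine | ON(C1CC1)CCCCCCCCCCCCCc1cccnc1 | intermediate
7 | N-cyclopropyl-N-[13-(pyridin-3-yl)tridecyl]-O-(triisopropylsilyl)hydroxylamine | CC(C)[Si](C(C)C)(C(C)C)ON(C1CC1)CCCCCCCCCCCCCc1cccnc1 | intermediate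
8 | non-8-enoic acid | C=CCCCCCCC(=O)O | starting material
9 | 1-(non-8-enoyl)imidazole | C=CCCCCCCC(=O)n1ccnc1 | intermediate
10 | N-methoxy-N-methylnon-8-enamide | C=CCCCCCCC(=O)N(C)OC | intermediate
11 | 3-bromopyridine | Brc1cccnc1 | starting material
12 | 9-(9-borabicyclo[3.3.1]nonan-9-yl)-N-methoxy-N-methylnonanamide | CON(C)C(=O)CCCCCCCCB1C2CCCC1CCC2 | intermediate
13 | N-methoxy-N-methyl-9-(pyridin-3-yl)nonanamide | CON(C)C(=O)CCCCCCCCc1cccnc1 | intermediate
14 | 11-(pyridin-3-yl)undec-1-en-3-one | C=CC(=O)CCCCCCCCc1cccnc1 | intermediate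
15 | ring-opened distonic radical cation (primary carbon radical, N-[13-(pyridin-3-yl)tridecyl]-N-[(triisopropylsilyl)oxy]propan-1-iminium) | [CH2]CC=[N+](O[Si](C(C)C)(C(C)C)C(C)C)CCCCCCCCCCCCCc1cccnc1 | intermediate
16 | 1-[(2R)-2-{[13-(pyridin-3-yl)tridecyl][(triisopropylsilyl)oxy]amino}cyclopentyl]-9-(pyridin-3-yl)nonan-1-one, (1S,2R)-cis and (1R,2R)-trans epimers | O=C(CCCCCCCCc1cccnc1)C1CCC[C@H]1N(O[Si](C(C)C)(C(C)C)C(C)C)CCCCCCCCCCCCCc1cccnc1 | intermediate
17 | 1-[(2R)-2-{hydroxy[13-(pyridin-3-yl)tridecyl]amino}cyclopentyl]-9-(pyridin-3-yl)nonan-1-one, both C1 epimers | O=C(CCCCCCCCc1cccnc1)C1CCC[C@H]1N(O)CCCCCCCCCCCCCc1cccnc1 | intermediate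
18 | (3aS,6aR)-3-[8-(pyridin-3-yl)octyl]-1-[13-(pyridin-3-yl)tridecyl]hexahydro-1H-cyclopenta[c][1,2]oxazol-3-ol, both C3 anomers | c1cncc(CCCCCCCCCCCCCN2OC(O)(CCCCCCCCc3cccnc3)[C@H]3CCC[C@H]32)c1 | intermediate
19 | pyrinodemin B, (3S,3aS,6aR)-3-[8-(pyridin-3-yl)octyl]-1-[13-(pyridin-3-yl)tridecyl]hexahydro-1H-cyclopenta[c][1,2]oxazole | c1cncc(CCCCCCCCCCCCCN2O[C@@H](CCCCCCCCc3cccnc3)[C@H]3CCC[C@H]32)c1 | target

Total step count: 9
Longest linear sequence: 6 steps (steps 1, 2, 3, 7, 8, 9; the enone arm, steps 4, 5, 6, 7, 8, 9, is equally long)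

Steps most likely to fail

Step 7. The silyloxyaminium radical cation may return the electron or lose its silyl group instead of opening the ring, the enone may oligomerise faster than the cascade turns over, or the ion pair may discriminate the two faces of the iminium poorly, so that 16 would form slowly or with low enantiomeric purity. The fallback uses known chemistry from the chiral pool; it sets out from 4, uses 11 at the end, and comes back at 19. N-Alkylation of commercial methyl (1S,2R)-2-aminocyclopentane-1-carboxylate hydrochloride with 4 (K2CO3, MeCN) should give methyl (1S,2R)-2-{[13-(pyridin-3-yl)tridecyl]amino}cyclopentane-1-carboxylate F1. Oxidation of the secondary amine with dibenzoyl peroxide and K2HPO4 in DMF should give methyl (1S,2R)-2-{(benzoyloxy)[13-(pyridin-3-yl)tridecyl]amino}cyclopentane-1-carboxylate F2. Methanolysis of the benzoate (K2CO3, MeOH) should free methyl (1S,2R)-2-{hydroxy[13-(pyridin-3-yl)tridecyl]amino}cyclopentane-1-carboxylate F3, which is not isolated and lactonises to the cis-fused (3aS,6aR)-1-[13-(pyridin-3-yl)tridecyl]hexahydro-3H-cyclopenta[c][1,2]oxazol-3-one F4. Addition of commercial oct-7-en-1-ylmagnesium bromide at −78 °C should stop at the hemiketal (3aS,6aR)-3-(oct-7-en-1-yl)-1-[13-(pyridin-3-yl)tridecyl]hexahydro-1H-cyclopenta[c][1,2]oxazol-3-ol F5. Ionic hydrogenation under the conditions of step 9 should give (3S,3aS,6aR)-3-(oct-7-en-1-yl)-1-[13-(pyridin-3-yl)tridecyl]hexahydro-1H-cyclopenta[c][1,2]oxazole F6. Hydroboration with 9-BBN gives the B-alkyl-9-BBN adduct of the octenyl isoxazolidine F7, which is coupled in the same flask with 11 (PdCl2(dppf), K3PO4) to deliver 19. In this fallback both ring-fusion centres come from the amino acid, and the two carbon–carbon bonds of the key step are not made at all.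

Step 8. While C3a is being epimerised by base, the hydroxylamine may be lost and re-added across the enone (retro-conjugate addition), which would erode the configuration at C6a; alternatively the epimerisation may stall and leave the trans isomer unconverted. The fallback sets out from 16 and comes back at 19 without passing through 18 and without a basic step. It is a one-flask intramolecular reductive etherification (Me3SiOTf, Et3SiH, CH2Cl2/MeCN, −40 °C to 0 °C), in which the silyl ether oxygen itself attacks the Lewis-acid-activated ketone and the oxocarbenium ion is reduced as it forms. C3a then equilibrates through the enol under acid, so no enolate and no free hydroxylamine are present. No new compound is isolated.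

Step 9. The hemiketal may open to its ketone tautomer under the Lewis acid and take up hydride in the open chain, which would give an acyclic alcohol of uncontrolled configuration at C3 instead of the ring. The fallback sets out from 18 and comes back at 19. The ring is first locked as the methyl ketal (MeOH, HC(OMe)3, pyridinium p-toluenesulfonate) to give (3aS,6aR)-3-methoxy-3-[8-(pyridin-3-yl)octyl]-1-[13-(pyridin-3-yl)tridecyl]hexahydro-1H-cyclopenta[c][1,2]oxazole F8, which cannot open to a ketone. The isolated ketal is then reduced with Et3SiH and Me3SiOTf through the same oxocarbenium ion, with hydride again entering from the convex face.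

Further compounds
F1 | step 7 | methyl (1S,2R)-2-{[13-(pyridin-3-yl)tridecyl]amino}cyclopentane-1-carboxylate | COC(=O)[C@H]1CCC[C@H]1NCCCCCCCCCCCCCc1cccnc1
F2 | step 7 | methyl (1S,2R)-2-{(benzoyloxy)[13-(pyridin-3-yl)tridecyl]amino}cyclopentane-1-carboxylate | COC(=O)[C@H]1CCC[C@H]1N(OC(=O)c1ccccc1)CCCCCCCCCCCCCc1cccnc1
F3 | step 7 | methyl (1S,2R)-2-{hydroxy[13-(pyridin-3-yl)tridecyl]amino}cyclopentane-1-carboxylate | COC(=O)[C@H]1CCC[C@H]1N(O)CCCCCCCCCCCCCc1cccnc1
F4 | step 7 | (3aS,6aR)-1-[13-(pyridin-3-yl)tridecyl]hexahydro-3H-cyclopenta[c][1,2]oxazol-3-one | c1cncc(CCCCCCCCCCCCCN2OC(=O)[C@H]3CCC[C@H]32)c1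
F5 | step 7 | (3aS,6aR)-3-(oct-7-en-1-yl)-1-[13-(pyridin-3-yl)tridecyl]hexahydro-1H-cyclopenta[c][1,2]oxazol-3-ol | c1cncc(CCCCCCCCCCCCCN2OC(O)(CCCCCCC=C)[C@H]3CCC[C@H]32)c1
F6 | step 7 | (3S,3aS,6aR)-3-(oct-7-en-1-yl)-1-[13-(pyridin-3-yl)tridecyl]hexahydro-1H-cyclopenta[c][1,2]oxazole | c1cncc(CCCCCCCCCCCCCN2O[C@@H](CCCCCCC=C)[C@H]3CCC[C@H]32)c1
F7 | step 7 | (3S,3aS,6aR)-3-[8-(9-borabicyclo[3.3.1]nonan-9-yl)octyl]-1-[13-(pyridin-3-yl)tridecyl]hexahydro-1H-cyclopenta[c][1,2]oxazole | c1cncc(CCCCCCCCCCCCCN2O[C@@H](CCCCCCCCB4C5CCCC4CCC5)[C@H]3CCC[C@H]32)c1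
F0 | step 8 | none | none
F8 | step 9 | (3aS,6aR)-3-methoxy-3-[8-(pyridin-3-yl)octyl]-1-[13-(pyridin-3-yl)tridecyl]hexahydro-1H-cyclopenta[c][1,2]oxazole | c1cncc(CCCCCCCCCCCCCN2OC(OC)(CCCCCCCCc3cccnc3)[C@H]3CCC[C@H]32)c1
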